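Numbering: chromene atoms O1–C8a are unprimed, bicycloheptane atoms C1'–C7' are primed (spiro atom C2 = C2'); ring A is the trione ring, ring B the dihydropyran.
Retrosynthesis cuts O1–C2' first (ring B opens to a trione enol and a C3=C2' alkene), then C3–C4 (alkenylboron donor plus alkylidene-trione acceptor), and finally C4=C4a (Knoevenagel) and C3=C2' (boron-Wittig).
Forward: ring A arises by dearomatising tetramethylation of phloroacetophenone and the bicycle is bought as (+)-β-pinene. The halves are joined at C3–C4, and ring B, the only ring built, closes last at O1–C2'.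
Enabling feature: C4 (H, isopropyl) is the β-carbon of the exocyclic enone C4=C4a–C=O, which ring A holds s-cis, and O1 sits on tertiary C2' beside the C3 methylene. C3 can therefore arrive as a boron-bound sp2 carbon, and the alkene it brings later takes up the enol oxygen.
Stereochemistry: C1'/C5' come from (1R,5R)-β-pinene, C4 from a chiral 3,3'-diaryl-BINOL catalyst (Re-face delivery), and C2' from O-attack anti to the C6' gem-dimethyl bridge.

Key step: step 7

Assumption: (1R,5R)-(+)-β-pinene is taken as a catalogue compound of high enantiomeric purity, checked by chiral GC before use, since it fixes both bridgeheads.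
Assumption: the (S)-diol is written as the antipode that serves the Re face of C4. The sense cannot be derived safely for this new acceptor, so both antipodes are tried once and the one leading to the target diastereomer is kept.

Step 1
Reactants: 1 2,4,6-trihydroxyacetophenone
Product: 2 acetylsyncarpic acid (2-acetyl-3-hydroxy-4,4,6,6-tetramethylcyclohex-2-ene-1,5-dione)
Conditions: MeI (6 equiv), NaOMe (5 equiv), MeOH, reflux; then aq HCl
Reagents that add atoms: iodomethane (MeI), CI
Why: Exhaustive dearomatising C-methylation: the phloroglucinol enolates are alkylated on carbon until both free ring positions are quaternary, while the acetyl-bearing carbon stays untouched as the most stabilised and least nucleophilic tricarbonyl enolate, a long-established entry to acylsyncarpic acids.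

Step 2
Reactants: 2 acetylsyncarpic acid
Product: 3 syncarpic acid (2,2,4,4-tetramethylcyclohexane-1,3,5-trione)
Conditions: 6 M aq HCl, reflux
Reagents that add atoms: none
Why: Acid-promoted retro-Claisen deacylation: water adds to the exocyclic acetyl carbonyl of the tricarbonylmethane unit and the stabilised trione enol leaves, a standard deacetylation of acylsyncarpic acids.

Step 3
Reactants: 3 syncarpic acid; 4 isobutyraldehyde
Product: 6 isobutylidenesyncarpic acid (2,2,4,4-tetramethyl-6-(2-methylpropylidene)cyclohexane-1,3,5-trione), via Mannich base 5 (not isolated)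
Conditions: piperidine (1.1 equiv), CH2Cl2, rt; then 2 M aq HCl, rt; used at once
Reagents that add atoms: none
Why: Knoevenagel condensation run through the Mannich base, so that the enone is released only under acid, where neither Michael addition of a second trione nor base-induced tautomerisation to the dienol can compete.

Step 4
Reactants: 7 (1R,5R)-(+)-β-pinene
Product: 9 (1S,5R)-(−)-nopinone, via secondary ozonide 8 (not isolated)
Conditions: O3, CH2Cl2, −78 °C; then Me2S, −78 °C → rt
Reagents that add atoms: ozone, [O-][O+]=O
Why: Ozonolysis with reductive work-up cleaves the only C=C bond to the ketone and formaldehyde without touching the bridgeheads, whose arrangement is carried over (the C1 descriptor changes from R to S only through the priority change).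

Step 5
Reactants: 9 (1S,5R)-(−)-nopinone; 10 bis(pinacolatoboryl)methane
Product: 13 pinacol (E)-{[(1R,5R)-6,6-dimethylbicyclo[3.1.1]heptan-2-ylidene]methyl}boronate, via lithiated diborylmethane 11 (not isolated), via lithium alkoxide adduct 12 (not isolated)
Conditions: 10 (1.2 equiv), LiTMP (lithium 2,2,6,6-tetramethylpiperidide, from the amine and n-BuLi), THF, 0 °C; then 9, −78 °C → rt; H2O
Reagents that add atoms: none
Why: Boron-Wittig olefination: the boron-stabilised carbanion 11 adds to the ketone from the face anti to the gem-dimethyl bridge and alkoxide 12 loses its boron-bound oxygen by syn B–O elimination, leaving the remaining boron on the less crowded C3' side (E), a geometry that has no consequence later.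

Step 6
Reactants: 13 pinacol alkenylboronate
Product: 14 (E)-{[(1R,5R)-6,6-dimethylbicyclo[3.1.1]heptan-2-ylidene]methyl}boronic acid
Conditions: NaIO4 (3 equiv), NH4OAc (3 equiv), acetone–H2O, rt
Reagents that add atoms: water, O
Why: Oxidative cleavage of a pinacol boronate: the hydrolysis equilibrium is pulled over by periodate glycol cleavage of the released pinacol in a near-neutral buffer, under which the alkenyl C–B bond and the strained bicycle should survive.

Step 7
Reactants: 6 isobutylidenesyncarpic acid (freshly made); 14 alkenylboronic acid
Product: 17 2-{(1S)-1-[(E)-((1S,5R)-6,6-dimethylbicyclo[3.1.1]heptan-2-ylidene)methyl]-2-methylpropyl}-3-hydroxy-4,4,6,6-tetramethylcyclohex-2-ene-1,5-dione, via binaphthyl alkenylboronate 15 (not isolated), via boron enolate 16 (not isolated)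
Conditions: 14 (1.3 equiv), (S)-3,3'-bis(pentafluorophenyl)-BINOL (20 mol %), 4 Å MS, toluene, 0 °C → rt, no base; then H2O
Reagents that add atoms: none
Why: Proposed new method: boronic acid 14 condenses with the diol to the Lewis-acidic cyclic boronate 15, whose boron binds the ring-A carbonyl lying cis to the C4–H of 6 and passes its alkenyl carbon (future C3) to C4 through a six-membered chair-like transition state; ligand exchange with fresh 14 releases the diol and leaves boron enolate 16, which water converts to 17. The closest known reaction type is the 3,3'-disubstituted-BINOL-catalysed enantioselective conjugate addition of alkenylboronic acids and esters to enones that can adopt the s-cis form and to ortho-quinone methides, whereas a 2-alkylidene-1,3,5-trione acceptor and a β,β-dialkyl alkenylboron donor have not been shown. No ring closes in this step. The only new stereocentre, C4, is set by the catalyst, whose 3,3'-aryl groups leave the Re face of C4 open (S in 17, R in the target after the priority change), the remote bicycle of 14 contributing little. The step needs a catalysed 1,4-transfer that outruns both the uncatalysed addition and the tautomerisation of 6, and it needs a single binding mode: the C4=C4a–C=O unit is locked s-cis by ring A and doubly activated, the carbonyl cis to the isopropyl group is closed by allylic strain so that 6 behaves as one (E)-enone, and the base-free, dry medium keeps 6 from slipping to its dienol. The E geometry of 14 is carried into 17 and is erased in the next step.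

Step 8
Reactants: 17 alkenyl trione enol
Product: 19 (4R,1'S,2'S,5'R)-4-isopropyl-6,6,6',6',8,8-hexamethyl-3,4-dihydrospiro[chromene-2,2'-bicyclo[3.1.1]heptane]-5,7(6H,8H)-dione (target), via pinan-2-yl cation enolate zwitterion 18 (not isolated)
Conditions: (PhO)2P(O)OH (5 mol %), HFIP–CH2Cl2 (1:4), −20 → 0 °C
Reagents that add atoms: none
Why: Acid-mediated Markovnikov cycloisomerisation of a 2-(3,3-dialkylallyl)-1,3-dione to a 2,2-dialkyldihydropyran (intramolecular hydroalkoxylation, 6-endo-trig): the proton goes to C3, the charge of 18 sits on tertiary C2' within reach of the ring-A oxygen, and C–O collapse on the C7' side, anti to the C6' gem-dimethyl bridge, sets 2'S with C3 syn to the bridge, while the weak acid, the low temperature and the intramolecular trap are meant to keep collapse ahead of cyclobutane opening or Wagner–Meerwein shift, and C4 is not touched.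

Compound list
1 | 2,4,6-trihydroxyacetophenone (phloroacetophenone) | CC(=O)c1c(O)cc(O)cc1O | starting material
2 | acetylsyncarpic acid, 2-acetyl-3-hydroxy-4,4,6,6-tetramethylcyclohex-2-ene-1,5-dione (enol form) | CC(=O)C1=C(O)C(C)(C)C(=O)C(C)(C)C1=O | intermediate
3 | syncarpic acid, 2,2,4,4-tetramethylcyclohexane-1,3,5-trione | CC1(C)C(=O)CC(=O)C(C)(C)C1=O | intermediate
4 | isobutyraldehyde (2-methylpropanal) | CC(C)C=O | starting material
5 | Mannich base, 3-hydroxy-4,4,6,6-tetramethyl-2-[2-methyl-1-(piperidin-1-yl)propyl]cyclohex-2-ene-1,5-dione (racemic) | CC(C)C(N1CCCCC1)C1=C(O)C(C)(C)C(=O)C(C)(C)C1=O | intermediate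
6 | isobutylidenesyncarpic acid, 2,2,4,4-tetramethyl-6-(2-methylpropylidene)cyclohexane-1,3,5-trione | CC(C)C=C1C(=O)C(C)(C)C(=O)C(C)(C)C1=O | intermediate
7 | (1R,5R)-(+)-β-pinene, 6,6-dimethyl-2-methylidenebicyclo[3.1.1]heptane | C=C1CC[C@@H]2C[C@H]1C2(C)C | starting material
8 | secondary ozonide of 7, 1,2,4-trioxolane spiro-fused at C2 of the bicycle (bridgeheads as in 7, spiro centre undefined) | C1OC2(OO1)CC[C@@H]1C[C@H]2C1(C)C | intermediate
9 | (1S,5R)-(−)-nopinone, 6,6-dimethylbicyclo[3.1.1]heptan-2-one | O=C1CC[C@@H]2C[C@H]1C2(C)C | intermediate
10 | bis(pinacolatoboryl)methane, bis(4,4,5,5-tetramethyl-1,3,2-dioxaborolan-2-yl)methane | CC1(C)OB(CB2OC(C)(C)C(C)(C)O2)OC1(C)C | starting material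
11 | lithio-bis(pinacolatoboryl)methane | [Li]C(B1OC(C)(C)C(C)(C)O1)B1OC(C)(C)C(C)(C)O1 | intermediate
12 | lithium alkoxide from addition of 11 to 9 (diborylmethyl group anti, oxygen syn to the gem-dimethyl bridge) | [Li]O[C@@]1(C(B2OC(C)(C)C(C)(C)O2)B2OC(C)(C)C(C)(C)O2)CC[C@@H]2C[C@H]1C2(C)C | intermediate
13 | pinacol (E)-{[(1R,5R)-6,6-dimethylbicyclo[3.1.1]heptan-2-ylidene]methyl}boronate (boron cis to C3') | CC1(C)OB(/C=C2\CC[C@@H]3C[C@H]2C3(C)C)OC1(C)C | intermediate
14 | (E)-{[(1R,5R)-6,6-dimethylbicyclo[3.1.1]heptan-2-ylidene]methyl}boronic acid | OB(O)/C=C1\CC[C@@H]2C[C@H]1C2(C)C | intermediate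
15 | cyclic (S)-3,3'-bis(pentafluorophenyl)-1,1'-binaphthalene-2,2'-diyl ester of 14 (the S axis cannot be written in the SMILES) | B1(/C=C2\CC[C@@H]3C[C@H]2C3(C)C)Oc2c(-c3c(F)c(F)c(F)c(F)c3F)cc3ccccc3c2-c2c(O1)c(-c3c(F)c(F)c(F)c(F)c3F)cc3ccccc23 | intermediate
16 | O-dihydroxyboryl enolate of 17 (side-chain carbon S, alkene E) | CC(C)[C@@H](/C=C2\CC[C@@H]3C[C@H]2C3(C)C)C1=C(OB(O)O)C(C)(C)C(=O)C(C)(C)C1=O | intermediate
17 | 2-{(1S)-1-[(E)-((1S,5R)-6,6-dimethylbicyclo[3.1.1]heptan-2-ylidene)methyl]-2-methylpropyl}-3-hydroxy-4,4,6,6-tetramethylcyclohex-2-ene-1,5-dione (bridgeheads spatially as in 7) | CC(C)[C@@H](/C=C2\CC[C@@H]3C[C@H]2C3(C)C)C1=C(O)C(C)(C)C(=O)C(C)(C)C1=O | intermediate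
18 | zwitterion of 17 protonated at C3 (cation at C2', enolate in ring A, C4 and bridgeheads as in 19) | CC(C)[C@@H](C[C+]2CC[C@@H]3C[C@H]2C3(C)C)C1=C([O-])C(C)(C)C(=O)C(C)(C)C1=O | intermediate
19 | (4R,1'S,2'S,5'R)-4-isopropyl-6,6,6',6',8,8-hexamethyl-3,4-dihydrospiro[chromene-2,2'-bicyclo[3.1.1]heptane]-5,7(6H,8H)-dione, O1 anti and C3 syn to the gem-dimethyl bridge | CC(C)[C@H]1C[C@]2(CC[C@@H]3C[C@H]2C3(C)C)OC2=C1C(=O)C(C)(C)C(=O)C2(C)C | target

Total step count: 8. Longest linear sequence: 5 steps (steps 1, 2, 3, 7, 8 or steps 4, 5, 6, 7, 8).

Steps most likely to fail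

Step 7. Three things may go wrong:
- Alkenyl transfer from the crowded β,β-dialkyl boronate to the β-branched acceptor may be sluggish.
- An uncatalysed background addition may erode the facial selectivity at C4.
- The acceptor may tautomerise before it is consumed.

The fallback sets out from 9 and 6 and comes back at 17. It replaces catalyst control by a stoichiometric organocopper addition followed by separation of diastereomers, all of it classical chemistry. Wittig bromomethylenation of 9 ((bromomethyl)triphenylphosphonium bromide, KOt-Bu, THF, −78 °C → rt) should give 2-(bromomethylidene)-6,6-dimethylbicyclo[3.1.1]heptane F1; either alkene isomer is usable. Bromine–lithium exchange with t-BuLi (2 equiv, Et2O, −78 °C) gives the alkenyllithium F2. CuBr·SMe2 converts this to the alkenylcopper F3, which adds in 1,4-fashion to the doubly activated alkylidene dicarbonyl unit of 6 at −78 °C. Compound 17 then forms together with the C4 epimer of 17 F4. Because the bicycle is enantiopure, the two are diastereomers and are separated by chromatography.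

Step 8. Three things may go wrong:
- The C2' cation may rearrange (cyclobutane opening to a p-menthenyl system or Wagner–Meerwein shift) faster than C–O collapse.
- The tertiary vinylogous ester product may re-ionise under the acid and drain into rearranged material.
- The oxygen may attack the bridge-side face.

The fallback sets out from 6 and 7 and comes back at 19. It is the acid-free thermal inverse-electron-demand oxa-Diels–Alder reaction, with the O=C–C4a=C4 unit of 6 as the heterodiene and the exocyclic alkene of 7 as the 2π partner (excess 7, toluene, 80–110 °C). This reaction type is known for alkylidene-1,3-diones with 1,1-disubstituted terpene alkenes. C3–C4 and O1–C2' form in one event on the alkene face anti to the bridge, with oxygen on the more substituted carbon and no free cation. C4 is not controlled, so 19 is expected with the C4 epimer of 19 F5 and is obtained by chromatographic separation.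

Step 5. The hindered boron-stabilised carbanion may enolise 9, or the bulky nucleophile may fail to reach the carbonyl next to the bridgehead. The fallback sets out from 7 and comes back at 13, so no carbonyl addition is needed at all. It is a dehydrogenative vinylic C–H borylation of the exocyclic methylene with B2pin2 and trans-RhCl(CO)(PPh3)2 (3 mol %) in toluene–MeCN at 80 °C, a known route from methylenecycloalkanes to trisubstituted alkenyl pinacol boronates. It makes no compound outside the list and also bypasses step 4.

Further compounds
F1 | step 7 | (E)-2-(bromomethylidene)-6,6-dimethylbicyclo[3.1.1]heptane (bridgeheads as in 7, one alkene isomer drawn) | Br/C=C1\CC[C@@H]2C[C@H]1C2(C)C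
F2 | step 7 | [(6,6-dimethylbicyclo[3.1.1]heptan-2-ylidene)methyl]lithium (bridgeheads as in 7) | [Li]/C=C1\CC[C@@H]2C[C@H]1C2(C)C
F3 | step 7 | [(6,6-dimethylbicyclo[3.1.1]heptan-2-ylidene)methyl]copper (bridgeheads as in 7) | [Cu]/C=C1\CC[C@@H]2C[C@H]1C2(C)C
F4 | step 7 | C4 epimer of 17 (side-chain carbon R) | CC(C)[C@H](/C=C2\CC[C@@H]3C[C@H]2C3(C)C)C1=C(O)C(C)(C)C(=O)C(C)(C)C1=O
F5 | step 8 | C4 epimer of 19 (4S,1'S,2'S,5'R) | CC(C)[C@@H]1C[C@]2(CC[C@@H]3C[C@H]2C3(C)C)OC2=C1C(=O)C(C)(C)C(=O)C2(C)C
F0 | step 5 | none | none
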